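Readings and results were computed on assumed constants, and the scatter is random.

The left-handed product climbs in elm to 25% by 4.00 min, while the left-handed substrate falls to 28% and the right-handed substrate stands at 43%, so the flask is a kinetic resolution and its remainder grows rich in right-handed substrate.

the same everywhere: left-handed substrate 0.25 M; right-handed substrate 0.25 M; free catalyst 0.2 mol%
- larch: reagent 0.52 equiv (fed, over 20 s); run made earlier; the fed solution adds 0.25 times the starting volume
- elm: reagent 0.79 equiv (fed, over 20 s); run made earlier; the fed solution adds 0.25 times the starting volume
- dawn: reagent 1.20 equiv (fed, over 20 s); the fed solution adds 0.25 times the starting volume; time 4.0 min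
- summer: reagent 0.800 equiv (fed, over 20 s); the fed solution adds 0.25 times the starting volume; time 4.0 min

| run | time / min | right-handed substrate / % | left-handed substrate / % | left-handed product / % |
|---|---|---|---|---|
| larch | 1.00 | 47 | 44 | 6 |
| larch | 2.00 | 46 | 37 | 8 |
| larch | 3.00 | 48 | 32 | 14 |
| larch | 4.00 | 48 | 34 | 16 |
| elm | 0.333 | 46 | 46 | 6 |
| elm | 0.667 | 46 | 42 | 9 |
| elm | 1.50 | 47 | 34 | 11 |
| elm | 4.00 | 43 | 28 | 25 |

(scatter of a reading: 2 percentage points)

- free catalyst is single-handed; left-handed substrate and right-handed substrate are mirror images of each other, charged as a racemate, each of them at the stated concentration
- charges are per starting volume, the dose included; the dosed solution carries all of it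
- an excess is below zero if the other one leads

- which one finishes higher in excess of right-handed substrate over left-handed substrate among what is left of the two ("neither" within 2 percentage points) (dawn / summer / neither)
- excess of right-handed substrate over left-handed substrate among what is left of the two at the end, dawn
- excess of right-handed substrate over left-handed substrate among what is left of the two at the end, summer

Let x and y be the fractions of the left-handed and right-handed substrate left of their own charges. The elm end readings give 3.84 for s, the selectivity factor: ln x divided by ln y. It is a reading, carrying a scatter of 2 percentage points on each value. With s held, y is x raised to the inverse of s, and the excess, (y − x)/(y + x), rises as x falls.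

The question turned round is therefore what would let summer match dawn: with s held, x in dawn must be no lower than in summer. Take D, minus ln x per equivalent of reagent charged, at the same time of reading. Larch gives 0.742 and elm 0.734, across a dose step of 1.52 times. To stand level with a summer at the mean of these two readings, dawn would need D down at 0.492, below both readings.

Carrying the mean, 0.738, to both flasks puts x at 0.413 in dawn and 0.554 in summer. My reckoning then gives excesses of 31.6% in dawn and 21.5% in summer.

The forecast also names dawn, but with higher figures, 40% (32% to 47%) for dawn and 23% (18% to 28%) for summer, holding that “the higher dose clearly gives more”.

Dawn finishes higher, at 36.9% against 23.9% for summer.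

    2 free catalyst ⇌ resting dimer, settled at all times (K = 4.40 × 10⁵ /M)
    reagent + catalyst intermediate B → free catalyst + right-handed product (k = 280 /M/s)
    free catalyst + right-handed substrate ⇌ catalyst intermediate B (K = 1.40 /M, k = 1100 /M/s)
    reagent + catalyst intermediate A → free catalyst + left-handed product (k = 820 /M/s)
    free catalyst ⇌ dormant form (K = 2.30, k = 0.0470 /s)
    free catalyst + left-handed substrate ⇌ catalyst intermediate A (K = 2.10 /M, k = 14000 /M/s)
    reagent → decomposition product (k = 3.60 × 10⁻⁵ /s)

The neighbour of dawn holds 0.05 mol% of free catalyst, a quarter of the recipe, with the reagent and the time unchanged. It keeps 55% of its charged left-handed substrate unbound, against 37% in dawn. With s, that x gives an excess of 21.6%, and the neighbour ends at 22.8%, down beside summer's 23.9%.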